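**Retrosynthetic overview**
1. Hyphenrone F ⇒ (+)-hyperforin. The cyclooctane is the periphery of the bicyclo[3.3.1]nonane. It is unveiled by C3 hydroxylation, transannular hemiketal formation, retro-Claisen cleavage of C1–C9, lactone opening and loss of C9 as CO2.
2. Hyperforin ⇒ its O4-methyl ether ⇒ one-pot dearomative [3+3] annulation of an aromatic acylphloroglucinol with a C15 1,3-cyclic sulfate. C5–C6 forms first (SN2), then C1–C8 (tertiary centre, inversion).
3. Cyclic sulfate ⇒ 1,3-diol ⇒ (2R,3S)-epoxynerol + prenylcopper ⇒ nerol. The asymmetric epoxidation is the only source of chirality.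
4. Acylphloroglucinol ⇒ 1,3,5-trimethoxybenzene + isobutyryl chloride + prenyl bromide.
5. Ring order: aromatic ring (bought) → dearomatised ring → second six-membered ring (bicyclo[3.3.1]nonane) → transient oxa-bridge and γ-lactone → eight-membered ring.

Assumption: C1 (between two ketones) and C5 (next to one ketone) of the target are epimerisable, so their natural configuration is taken to be the one reached by ketonisation and equilibration in the last step. Atom numbers are those of hyperforin (C1 acyl-bearing, C3 carbinol, C5 and C7 prenyl-bearing methines, C8 quaternary, C9 the one-carbon bridge that is lost). In this numbering the target is (1R,3R,5S,7S,8R).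

**Step 1**
Reactants: 1 1,3,5-trimethoxybenzene; 2 isobutyryl chloride
Product: 3 1-(2,6-dihydroxy-4-methoxyphenyl)-2-methylpropan-1-one
Conditions: AlCl3 (4 equiv), PhCl, 0 °C, then 90 °C; ice/aq HCl
Reagents that add atoms: none
Why: Friedel–Crafts acylation of the activated arene is followed in the same pot by chelation-directed ether cleavage, in which AlCl3 bound to the new ketone removes only the two ortho methyl groups and leaves the para OMe that later keeps O4 and C3 out of play; no stereocentre is formed.

**Step 2**
Reactants: 3 1-(2,6-dihydroxy-4-methoxyphenyl)-2-methylpropan-1-one; 4 prenyl bromide (2.2 equiv)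
Product: 5 1-[2,6-dihydroxy-4-methoxy-3,5-bis(3-methylbut-2-en-1-yl)phenyl]-2-methylpropan-1-one
Conditions: KOH (2.2 equiv), H2O, 0 °C → rt
Reagents that add atoms: none
Why: This is a twofold C-alkylation of an ambident phloroglucinol phenolate with an allylic bromide in water, where hydrogen bonding to the oxygens directs the electrophile to the two free ring carbons; no stereocentre is formed.

**Step 3**
Reactants: 6 nerol
Product: 7 [(2R,3S)-3-methyl-3-(4-methylpent-3-en-1-yl)oxiran-2-yl]methanol ((2R,3S)-2,3-epoxynerol)
Conditions: Ti(OiPr)4 (5 mol %), D-(−)-diethyl tartrate (7 mol %), t-BuOOH, 4 Å MS, CH2Cl2, −20 °C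
Reagents that add atoms: tert-butyl hydroperoxide, CC(C)(C)OO
Why: The Katsuki–Sharpless asymmetric epoxidation touches only the allylic alkene bound through the titanium alkoxide and, with the D-tartrate, gives the (2R,3S)-epoxide (about 90–94% ee), so the C8 carbinol centre and the absolute configuration of the whole route are fixed here.

**Step 4**
Reactants: 7 (2R,3S)-2,3-epoxynerol; 8 prenyl chloride
Product: 10 (2S,3S)-3,7-dimethyl-2-(3-methylbut-2-en-1-yl)oct-6-ene-1,3-diol, via prenylmagnesium chloride 9 (not isolated)
Conditions: 8, Mg, THF, 0 °C; separately 7, MeMgCl (1.0 equiv), THF, −40 °C; combine, CuBr·SMe2 (10 mol %), −40 → 0 °C; aq NH4Cl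
Reagents that add atoms: none
Why: In this copper-catalysed SN2 opening of a 2,3-epoxy alcohol by an allylic Grignard reagent, attack is possible only at the non-quaternary epoxide carbon C7, occurs with inversion (C7 becomes S) and gives the linear prenyl group by reductive elimination at the unhindered primary terminus of the allylcopper species, while the C8–O bond and its configuration are untouched.

**Step 5**
Reactants: 10 (2S,3S)-3,7-dimethyl-2-(3-methylbut-2-en-1-yl)oct-6-ene-1,3-diol
Product: 11 (4S,5S)-4-methyl-5-(3-methylbut-2-en-1-yl)-4-(4-methylpent-3-en-1-yl)-1,3,2-dioxathiane 2,2-dioxide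
Conditions: NaH (2.2 equiv), THF, 0 °C; 1,1'-sulfonyldiimidazole (1.1 equiv), −20 °C → rt; cold aqueous work-up, used at once
Reagents that add atoms: 1,1'-sulfonyldiimidazole, O=S(=O)(n1ccnc1)n1ccnc1
Why: Cyclic sulfate formation by double sulfuryl transfer to the dialkoxide is an oxidant-free alternative to the sulfite/oxidation sequence that spares both trisubstituted alkenes and breaks no C–O bond, so C7 and C8 are retained.

**Step 6**
Reactants: 5 1-[2,6-dihydroxy-4-methoxy-3,5-bis(3-methylbut-2-en-1-yl)phenyl]-2-methylpropan-1-one; 11 cyclic sulfate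
Product: 13 hyperforin O4-methyl enol ether, via tertiary alkyl sulfate 12 (not isolated)
Conditions: 5, LiN(SiMe3)2 (2.05 equiv), THF, 0 °C; 11 (1.1 equiv), 0 → 35 °C; then (CF3)2CHOH (4 vol), 45 °C
Reagents that add atoms: none
Why: Proposed new method: this is a dearomative [3+3] annulation in which the cyclic sulfate plays the part of the biosynthetic diphosphates; the dilithium phenolate of 5 is C-alkylated at a prenyl-bearing carbon by the primary C–O end (closest known types: alkylative dearomatisation of acylphloroglucinols with primary alkyl triflates, and double alkylation of malonates with cyclic sulfates), the remaining tertiary alkyl sulfate ionises in (CF3)2CHOH, and the contact ion pair is captured from the rear by C1 of the triketone monoanion, which is the only anionic carbon because O4 is methylated (hence the bridgehead-acyl skeleton) and whose oxygens are shielded by hydrogen bonding, through a chair with the C7 prenyl equatorial, so that C8 is inverted to R and C1 is set; C5 forms about 1:1 in the first bond formation and only the epimer drawn can reach this chair, the other ending as elimination or O-alkylation products that are removed by chromatography.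

**Step 7**
Reactants: 13 hyperforin O4-methyl enol ether
Product: 14 (+)-hyperforin
Conditions: LiCl (10 equiv), DMSO, 120 °C; dilute aq HCl work-up; Ar, dark
Reagents that add atoms: none
Why: Nucleophilic demethylation of a vinylogous methyl ester (Krapcho-type SN2 attack of chloride on the methyl carbon) frees the enolised β-diketone without touching the alkenes or any stereocentre.

**Step 8**
Reactants: 14 (+)-hyperforin
Product: 19 hyphenrone F, via 3-hydroxy trione 15 (not isolated), via C3–O–C9 hemiketal 16 (not isolated), via keto lactone 17 (not isolated), via keto acid 18 (not isolated)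
Conditions: KN(SiMe3)2 (1.05 equiv), THF, −78 °C; 2-(phenylsulfonyl)-3-phenyloxaziridine (1.2 equiv), −78 → 0 °C; aq KOH (3 equiv), 0 °C → rt; AcOH to pH 5, 50 °C
Reagents that add atoms: 2-(phenylsulfonyl)-3-phenyloxaziridine, O=S(=O)(N1OC1c1ccccc1)c1ccccc1
Why: Davis enolate hydroxylation, which leaves isolated alkenes alone at this temperature, occurs on the face of C3 syn to the one-carbon bridge because the other face is covered by the C6–C8 bridge (C3 becomes R), the alkoxide adds across the ring to C9, the hemiketal collapses by retro-Claisen cleavage of C1–C9 with the β-diketone enolate as leaving group, saponification and β-keto acid decarboxylation then excise C9 (the oxygen of water leaves again in CO2), and C5 and C1 are set by ketonisation on the C3–OH face and by equilibration of the labile β-diketone methine.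

**Compound list**
1 | 1,3,5-trimethoxybenzene | COc1cc(OC)cc(OC)c1 | starting material
2 | isobutyryl chloride | CC(C)C(=O)Cl | starting material
3 | 1-(2,6-dihydroxy-4-methoxyphenyl)-2-methylpropan-1-one | COc1cc(O)c(C(=O)C(C)C)c(O)c1 | intermediate
4 | prenyl bromide | CC(C)=CCBr | starting material
5 | 1-[2,6-dihydroxy-4-methoxy-3,5-bis(3-methylbut-2-en-1-yl)phenyl]-2-methylpropan-1-one | COc1c(CC=C(C)C)c(O)c(C(=O)C(C)C)c(O)c1CC=C(C)C | intermediate
6 | nerol | CC(C)=CCC/C(C)=C\CO | starting material
7 | (2R,3S)-2,3-epoxynerol | OC[C@H]1O[C@@]1(C)CCC=C(C)C | intermediate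
8 | prenyl chloride | CC(C)=CCCl | starting material
9 | prenylmagnesium chloride | CC(C)=CC[Mg]Cl | intermediate (not isolated)
10 | (2S,3S)-3,7-dimethyl-2-(3-methylbut-2-en-1-yl)oct-6-ene-1,3-diol | OC[C@H](CC=C(C)C)[C@@](C)(O)CCC=C(C)C | intermediate
11 | (4S,5S)-4-methyl-5-prenyl-4-(4-methylpent-3-en-1-yl)-1,3,2-dioxathiane 2,2-dioxide | O=S1(=O)OC[C@H](CC=C(C)C)[C@](C)(CCC=C(C)C)O1 | intermediate
12 | C5-alkylated, dearomatised ring (C5 quaternary as in hyperforin, C4–OMe enol ether, enolised C1 triketone) with side chain C7 (S) and C8 (S) bearing OSO3H; present as dilithium salt | COC1=C(CC=C(C)C)C(=O)C(C(=O)C(C)C)=C(O)[C@]1(CC=C(C)C)C[C@H](CC=C(C)C)[C@](C)(CCC=C(C)C)OS(=O)(=O)O | intermediate (not isolated)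
13 | hyperforin O4-methyl enol ether (OMe on the enol carbon next to the prenyl-bearing bridgehead C5) | CC(C)C(=O)[C@]12C(=O)C(CC=C(C)C)=C(OC)[C@](C1=O)(C[C@@H]([C@@]2(C)CCC=C(C)C)CC=C(C)C)CC=C(C)C | intermediate
14 | (+)-hyperforin | CC(C)C(=O)[C@]12C(=O)C(CC=C(C)C)=C(O)[C@](C1=O)(C[C@@H]([C@@]2(C)CCC=C(C)C)CC=C(C)C)CC=C(C)C | intermediate
15 | 3-hydroxyhyperforin trione (C3–OH syn to C9) | CC(C)C(=O)[C@]12C(=O)[C@@](O)(CC=C(C)C)C(=O)[C@](C1=O)(C[C@@H]([C@@]2(C)CCC=C(C)C)CC=C(C)C)CC=C(C)C | intermediate (not isolated)
16 | transannular hemiketal (oxygen bridge from C3 to C9) | CC(C)C(=O)[C@]12C(=O)[C@]3(CC=C(C)C)O[C@@]1(O)[C@@](CC=C(C)C)(C3=O)C[C@H](CC=C(C)C)[C@@]2(C)CCC=C(C)C | intermediate (not isolated)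
17 | cyclooctane-fused β-keto γ-lactone (C3–O–C9(=O)–C5), present as its C1 enolate | CC(C)=CCC[C@]1(C)[C@@H](CC=C(C)C)C[C@]2(CC=C(C)C)C(=O)[C@](OC2=O)(CC=C(C)C)C(=O)[C@H]1C(=O)C(C)C | intermediate (not isolated)
18 | C5 carboxylic acid (β-keto acid) of the cyclooctane | CC(C)=CCC[C@]1(C)[C@@H](CC=C(C)C)C[C@](C(=O)O)(CC=C(C)C)C(=O)[C@](O)(CC=C(C)C)C(=O)[C@H]1C(=O)C(C)C | intermediate (not isolated)
19 | hyphenrone F | CC(C)=CCC[C@]1(C)[C@@H](CC=C(C)C)C[C@H](CC=C(C)C)C(=O)[C@](O)(CC=C(C)C)C(=O)[C@H]1C(=O)C(C)C | target

**Total step count:** 8.
**Longest linear sequence:** 6 (6 → 7 → 10 → 11 → 13 → 14 → 19).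

**Steps most likely to fail**

Step 6 is the riskiest.
- The hindered ring carbon may be O-alkylated rather than C-alkylated.
- Compound 11 may eliminate or ionise before the SN2 event.
- C5 forms without selectivity.
- O9 may capture the tertiary centre instead of C1.

The fallback sets out from 10 (together with 5) and comes back to the route at 12. Diol 10 is converted with I2, PPh3 and imidazole at its primary hydroxyl into the hydroxy iodide F1. The dilithium salt of 5 is C-alkylated with this softer electrophile to give the isolable dearomatised tertiary alcohol F2, and its C5 epimers are separated on silica. The tertiary hydroxyl of the correct epimer is then sulfated with SO3·pyridine. This gives 12 as a single diastereomer, ready for ionisation in (CF3)2CHOH. The two bond formations are thus decoupled and the labile cyclic sulfate is bypassed.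

Step 8 is second.
- Hydroxide may attack C4 or C2 of the non-enolisable diketone instead of the lactone carbonyl.
- Acid 18 may relactonise faster than it loses CO2.
- C5 may ketonise to the wrong epimer.

The fallback sets out from 17 and comes back at 18. The cascade is stopped by a pH 7 quench after the oxaziridine stage and 17 is isolated. It is opened at −20 °C with lithium allyloxide in allyl alcohol/THF to give the allyl β-keto ester F3. The allyl group is removed under neutral conditions with Pd(PPh3)4 (zerovalent palladium) and morpholine at rt. This releases 18 as its morpholinium salt, which decarboxylates on gentle warming. A short treatment with K2CO3 in MeOH equilibrates C5 if needed.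

Step 4 is third.
- The prenyl nucleophile may couple through its tertiary terminus.
- Payne rearrangement or chlorohydrin formation may compete at the hindered C7.

The fallback sets out from 7 and comes back at 10. The epoxide is opened with the symmetrical allylmagnesium chloride and CuBr·SMe2 to give the allyl diol F4. Cross metathesis with 2-methylbut-2-ene, using the second-generation Hoveyda–Grubbs catalyst, then turns the allyl group into the prenyl group. The existing trisubstituted alkene only exchanges degenerately.

**Further compounds**
F1 | step 6 | hydroxy iodide, the primary iodide of diol 10 with the tertiary OH free and both stereocentres spatially unchanged | IC[C@H](CC=C(C)C)[C@@](C)(O)CCC=C(C)C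
F2 | step 6 | dearomatised tertiary alcohol, compound 12 with OH in place of OSO3H, C5 as in hyperforin | COC1=C(CC=C(C)C)C(=O)C(C(=O)C(C)C)=C(O)[C@]1(CC=C(C)C)C[C@H](CC=C(C)C)[C@](C)(CCC=C(C)C)O
F3 | step 8 | allyl β-keto ester, the allyl ester of acid 18 | CC(C)=CCC[C@]1(C)[C@@H](CC=C(C)C)C[C@](C(=O)OCC=C)(CC=C(C)C)C(=O)[C@](O)(CC=C(C)C)C(=O)[C@H]1C(=O)C(C)C
F4 | step 4 | allyl diol, (2S,3S)-2-allyl-3,7-dimethyloct-6-ene-1,3-diol | OC[C@H](CC=C)[C@@](C)(O)CCC=C(C)C
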